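## Structural features

The target 31 is a resveratrol trimer in which two oxygen heterocycles hang on one benzene ring (ring A): a 2,3-dihydrobenzofuran (O1', C2', C3', C3a'–C7a') and an oxolane (O1, C2–C5) bonded through C4 to C4' of ring A, which also carries the C6' hydroxyl. C2' bears a 4-hydroxyphenyl and C3' a 3,5-dihydroxyphenyl group, trans (2'R,3'R). The oxolane bears 4-hydroxyphenyl groups on C2 and C5 and a 3,5-dihydroxyphenyl group on C3 (2S,3R,4S,5S): the substituents on C3, C4 and C5 are all cis and the C2 aryl is trans to C3. The six stereocentres form two contiguous sets (C2'/C3' and C2–C5) separated by the flat ring A, so neither set can steer the other and each needs its own source of absolute configuration. The fragile points are the three benzylic C–O bonds para to an oxygenated aryl ring (C2'–O1', C2–O1, C5–O1), which ionise under acid and then epimerise or are captured by a neighbouring electron-rich ring. Also fragile are the eight phenols (air oxidation in base) and the all-cis C3/C4/C5 array, which is not the thermodynamic one. The real difficulty is the crowded C4–C4' bond between the two halves and keeping the cis triad and the benzylic ethers intact to the end. The key step exploits the 3,5-dihydroxyphenyl ring on C3': it has the oxygen pattern of a folded polyketide, its ipso carbon is a former ketone carbon attached to C3', and C3', being α to that ketone, rests trans to the C2' aryl group.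

## Logic of the disconnections

31 ⇒ 30. Only the eight O–CH3 bonds are cut. One ether type masks every phenol and tolerates organomagnesium, hydride, hydrogenation and Lewis-acid steps. Nothing is gained in skeleton. The demand is an eightfold cleavage that spares the three benzylic C–O bonds.

30 ⇒ 28 + 29. The C2–aryl bond of the oxolane is cut. C2 is the one ring carbon whose aryl group is trans to its neighbour, so an oxocarbenium ion at C2 can be arylated from the face left open by the three cis aryl groups. One stereocentre and one ring disappear from the problem. The forward step must trap the cation before it loses H3 or the C5–O bond ionises.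

28 ⇒ 27 ⇒ 26. The C2–H bond (hydride) and then the C3–H and C4–H bonds are removed. Cis addition of hydrogen to the planar ring of 26, away from the C5 aryl group, creates the all-cis triad in one operation, so three stereocentres are reduced to one (C5). The demand is saturation of a tetrasubstituted alkene without hydrogenolysis of the C5–O bond, and no base afterwards.

26 ⇒ 17 + 21 + CO2. The C4–C4' bond, the C2–C3 bond and the lactone C2–O1 bond are cut. Anti addition of an aryl–magnesium bond across the alkyne of 21, directed by its alkoxide, places the aryl group next to the carbinol and the metal cis to it, which is the geometry the lactone needs. This is the most convergent cut: it splits the molecule into two halves of similar size plus one carbon. The demand is that a hindered arylmagnesium adds to an internal alkyne and that the carbinol C–O bond of 21 never ionises.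

21 ⇒ 18 + 19. The carbinol–alkyne C–C bond is cut, leading to two commercial compounds. The forward addition must set the R configuration with high selectivity, because this centre later controls C3, C4 and C2.

17 ⇒ 16. Two O–CH3 bonds are cut. The phenols of 16 must be capped before 22 can exist.

16 ⇒ 15 (key step). One ring C–C bond of the C3' aryl group is cut, between the ipso carbon (chain C1) and its ring neighbour (chain C6). An aromatic ring is traded for an open 1,3,5-triketone chain attached through a ketone α to C3', where the trans arrangement is the stable one. The forward step must cyclise through carbon, not oxygen, and must not open the dihydrofuran ring.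

15 ⇒ 14 ⇒ 11 + 12. After adjustment of the oxidation level, the C1–C2 bond of the chain is cut (aldol). An aldehyde is chosen as acceptor because 13 adds to it at low temperature faster than it deprotonates C3'; an ester would be enolised instead. The demand is reaction at the terminal carbon of 13 and a mild oxidation afterwards.

11 ⇒ 10 ⇒ 9 ⇒ 8. After reduction and epimerisation, the C2'–C3' bond is cut (carbene C–H insertion). Both ring stereocentres then come from an achiral diazo ester: the catalyst sets C2' and thermodynamics sets C3'. The demand is 1,5-insertion into the benzylic ether C–H bond with high enantioselectivity next to an ortho bromine.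

8 ⇒ 6 ⇒ 4 + 5 ⇒ 1 + 2. The diazo group is traced to a ketone, the O–CH2 bond to a phenol alkylation and the aryl–CO bond to an acylation of 1, which ends at commercial materials. The acylation must go to C2 of 1 and only the methyl ether next to the new ketone may be removed.

## Other disconnections considered

Alternative 1: The oxolane of 30 is cut at O1–C2 and C2–C3, so C2 with its aryl group is removed as a carbene.
- Forward step: a copper carbene from the diazo compound A3 would add to the carbonyl oxygen of the α-aryl enone A2. The carbonyl ylide would close by 1,5-electrocyclisation to the dihydrofuran A1, with the C2 and C3 aryl groups trans. Hydrogenation of the remaining C4=C5 enol ether from the face away from the C3 aryl group would then give 30.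
- In favour: one step forms a ring and two bonds and delivers the C2/C3 trans relation directly; no lactol arylation and no carbomagnesiation are needed.
- Against, here: A3 is a non-stabilised diazo compound (hazard, azine and stilbene formation). C2 and C3 are remote from C2'/C3', so their absolute configuration must come from a chiral copper ligand, and such asymmetric annulations are established for diazoacetates, not aryldiazomethanes. A2 still requires a coupling of the hindered aryl group of 17 to an enone α-carbon. A1 is an acid-labile, fully substituted enol ether.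
- Comparison: on step economy the alternative is better, by about two steps in the oxolane part. On the final hydrogenation the two plans are equal (a tetrasubstituted alkene in both). On stereochemical logic the chosen plan is better founded: one catalyst-set centre (C5) relays to C3, C4 and C2, whereas the alternative needs catalyst control over two new centres next to a bulky, uncontrolling substituent.

Alternative 2: Ring A is cut at C4'–C5' and C3a'–C7a'.
- Forward step: the ynone A5, which already carries the complete oxolane, and the electron-rich diene A6 would undergo a [4+2] cycloaddition. Loss of methanol would aromatise the adduct to the 2-hydroxybenzophenone A4, whose ketone carbon is the future C3' and whose phenol is the future O1'.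
- In favour: the substitution pattern of ring A follows from the polarity of the two partners, which is better regiocontrol than the acylation of step 1. No aryl halide and no hindered aryl–metal reagent are needed. The oxolane is built on simple material.
- Against, here: the dihydrofuran ring must still be made from A4 (alkylation with 5, C2'–C3' bond formation, reduction). Its two stereocentres would be set late, beside an oxolane that cannot direct them, while the acid-labile oxolane and the epimerisable C4–H next to the alkyne must survive all of this. Ynones with a branched propargylic carbon are slow dienophiles.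
- Comparison: in construction of the arene the alternative is the better; in the handling of C2'/C3' the chosen plan is clearly better (set early, on a small molecule, by catalyst and thermodynamics). In step count the two are about equal, since the steps after A4 replace steps 2–9.

Alternative 3: The C2'–O1' bond of 17 is cut, giving the triarylethylene phenol A8.
- Forward step: a confined chiral imidodiphosphorimidate acid would protonate the alkene at C3', and the phenol oxygen would capture the 4-methoxybenzyl cation at C2' to give A7, which is the same compound as 17.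
- In favour: A8 is flat and should be reachable in about four steps. One catalytic step sets both stereocentres, with no diazo compound, no rhodium and no triketone. Because A7 is 17, the endgame is unchanged.
- Against, here: the enantio-determining event is a protonation that creates C3' next to a long-lived, planar, strongly stabilised cation. Reversible protonation would erode C3', and the cation can also be captured by the dimethoxyphenyl ring. Asymmetric hydroalkoxylation with such acids is established for aliphatic alkenols, not for phenols adding across electron-rich stilbenes flanked by an ortho bromine.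
- Comparison: on step economy the alternative is better (about five steps to 17 instead of nine). On trans selectivity the two are equal (thermodynamic in both). On certainty of absolute configuration the chosen plan is better, since its C–H insertion belongs to an established substrate class.

Key step: step 8

Remarks on the chemistry:
- Locants: primed atoms belong to the dihydrobenzofuran; the oxolane is numbered O1, C2 (aryl, former lactone carbonyl), C3 (dimethoxyphenyl), C4 (bonded to C4'), C5 (aryl); the chain of 15 is numbered C1 (on C3') to C6 (methyl).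
- DBF stands for (2R,3R)-3-(3,5-dimethoxyphenyl)-6-methoxy-2-(4-methoxyphenyl)-2,3-dihydro-1-benzofuran-4-yl.
- Correction: the ring closure of step 8 is of the 6-(enolendo)-exo-trig type, because the C5=C6 enolate bond lies inside the ring that forms; an enolexo label would be wrong. The structures themselves are consistent and need no change.
- Design change: C3' is set trans at the ester stage (step 4) and not left to the key step, because once the arene exists C3' can no longer be corrected.
- Assumption: Rh2(S-PTTL)4 is taken to give the 2R insertion product and (S)-BINOL the R alcohol; if either sense proved opposite, the mirror-image catalyst would be used with no other change.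

## Route

Step 1
Reactants: 1 1-bromo-3,5-dimethoxybenzene; 2 methyl chlorooxoacetate
Product: 4 methyl 2-(2-bromo-6-hydroxy-4-methoxyphenyl)-2-oxoacetate, via dimethoxy ketoester 3 (not isolated)
Conditions: AlCl3 (3 equiv), CH2Cl2, 0 °C, then 40 °C; aq. HCl
Reagents that add atoms: none
Why: Friedel–Crafts acylation should occur para to one methoxy group and ortho to the other, at C2 of 1; the aluminium chelate of the new ketone with the flanking methoxy group then loses chloromethane (chelation-directed demethylation), while the unchelated methoxy group stays.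

Step 2
Reactants: 4 methyl 2-(2-bromo-6-hydroxy-4-methoxyphenyl)-2-oxoacetate; 5 4-methoxybenzyl chloride
Product: 6 methyl 2-{2-bromo-4-methoxy-6-[(4-methoxybenzyl)oxy]phenyl}-2-oxoacetate
Conditions: K2CO3, n-Bu4NI (cat.), DMF, 50 °C
Reagents that add atoms: none
Why: Williamson ether synthesis at the free phenol with iodide catalysis; the benzylic CH2 introduced here is the future C2'.

Step 3
Reactants: 6 methyl 2-{2-bromo-4-methoxy-6-[(4-methoxybenzyl)oxy]phenyl}-2-oxoacetate
Product: 8 methyl 2-{2-bromo-4-methoxy-6-[(4-methoxybenzyl)oxy]phenyl}-2-diazoacetate, via tosylhydrazone 7 (not isolated)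
Conditions: TsNHNH2, MeOH, 60 °C; then DBU, CH2Cl2, 0 °C → rt
Reagents that add atoms: p-toluenesulfonohydrazide, Cc1ccc(cc1)S(=O)(=O)NN
Why: Condensation of the ketone with the hydrazide gives 7, and base-induced loss of p-toluenesulfinate (Bamford–Stevens reaction) should give the aryldiazoacetate.

Step 4
Reactants: 8 methyl 2-{2-bromo-4-methoxy-6-[(4-methoxybenzyl)oxy]phenyl}-2-diazoacetate
Product: 10 methyl (2R,3R)-4-bromo-6-methoxy-2-(4-methoxyphenyl)-2,3-dihydro-1-benzofuran-3-carboxylate (trans), via cis ester 9 (not isolated)
Conditions: Rh2(S-PTTL)4 (1 mol%), toluene, −60 °C; then NaOMe (0.3 equiv), MeOH, −60 °C → rt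
Reagents that add atoms: none
Why: Intramolecular 1,5 C–H insertion of the rhodium carbene into the benzylic ether C–H bond, in which the chiral carboxylate ligands set C2 (R) and the cis ester 9 forms kinetically. Methoxide then epimerises C3 through the ester enolate to the more stable trans isomer; C2 is untouched because ring opening by β-elimination would be the reverse of a 5-endo-trig closure.

Step 5
Reactants: 10 methyl (2R,3R)-4-bromo-6-methoxy-2-(4-methoxyphenyl)-2,3-dihydro-1-benzofuran-3-carboxylate
Product: 11 (2R,3R)-4-bromo-6-methoxy-2-(4-methoxyphenyl)-2,3-dihydro-1-benzofuran-3-carbaldehyde (trans)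
Conditions: DIBAL-H (1.1 equiv), CH2Cl2, −78 °C; Rochelle salt
Reagents that add atoms: none
Why: Partial reduction of an ester with DIBAL-H: the tetrahedral aluminium hemiacetal of this hindered ester should persist at −78 °C and release the aldehyde only on work-up; trans is also the stable arrangement of the aldehyde.

Step 6
Reactants: 11 (2R,3R)-4-bromo-6-methoxy-2-(4-methoxyphenyl)-2,3-dihydro-1-benzofuran-3-carbaldehyde; 12 acetylacetone
Product: 14 6-[(2R,3S)-4-bromo-6-methoxy-2-(4-methoxyphenyl)-2,3-dihydro-1-benzofuran-3-yl]-6-hydroxyhexane-2,4-dione (ring substituents trans as before, the C3 descriptor changes by the priority rules only; both carbinol epimers), via dilithio acetylacetone 13 (not isolated)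
Conditions: 12 (1.5 equiv), LDA (3.0 equiv), THF, 0 °C; then 11, −78 °C; aq. NH4Cl
Reagents that add atoms: none
Why: Aldol addition of a β-diketone dianion: the more basic terminal carbanion of 13 should attack the aldehyde at −78 °C faster than it deprotonates C3'; the new carbinol centre forms unselectively and is removed by the next oxidation.

Step 7
Reactants: 14 6-[(2R,3S)-4-bromo-6-methoxy-2-(4-methoxyphenyl)-2,3-dihydro-1-benzofuran-3-yl]-6-hydroxyhexane-2,4-dione
Product: 15 1-[(2R,3R)-4-bromo-6-methoxy-2-(4-methoxyphenyl)-2,3-dihydro-1-benzofuran-3-yl]hexane-1,3,5-trione (trans; largely enolised)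
Conditions: Dess–Martin periodinane (1.3 equiv), CH2Cl2, 0 °C → rt
Reagents that add atoms: none
Why: Dess–Martin oxidation of the β-hydroxy diketone to the 1,3,5-triketone under mild, non-basic conditions; the acetic acid released is too weak to drive pyranone formation and no base is present to start the cyclisation early.

Step 8
Reactants: 15 1-[(2R,3R)-4-bromo-6-methoxy-2-(4-methoxyphenyl)-2,3-dihydro-1-benzofuran-3-yl]hexane-1,3,5-trione
Product: 16 5-[(2R,3R)-4-bromo-6-methoxy-2-(4-methoxyphenyl)-2,3-dihydro-1-benzofuran-3-yl]benzene-1,3-diol (trans)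
Conditions: KOH (1 M, aq.), MeOH, argon, 25 → 40 °C; then 1 M HCl, 0 °C
Reagents that add atoms: none
Why: Hydroxide deprotonates the triketone, the enolate of the terminal methyl ketone (C6) adds to the C1 carbonyl bonded to C3', and the aldol loses water and tautomerises to the resorcinol, which makes the sequence irreversible (intramolecular aldol condensation with aromatisation). The closest known reaction type is the hydroxide-mediated cyclisation of 1,3,5-triketones, made from β-diketone dianions, to 5-substituted resorcinols, the laboratory counterpart of the folding step of stilbene synthase. The ring closes in the 6-(enolendo)-exo-trig mode, since the C5=C6 enolate bond lies inside the new six-membered ring and the attacked C=O is exocyclic. No stereocentre is created: C3' enters trans, stays α to a carbonyl until aromatisation, and any epimerisation through its enol can only return the trans isomer, the more stable one relative to C2', which the rhodium catalyst fixed in step 4. Carbon and not oxygen cyclisation is secured by the basic medium (acid would dehydrate the triketone to a 4-pyranone), and the competing aldol of C3' onto C5 gives a spiro ketol that cannot aromatise and reverts. C2' should be retained because opening of the furan ring by β-elimination of the phenoxide would be the reverse of a 5-endo-trig closure, with the C2'–O bond nearly orthogonal to the enolate π system, and because the polyanionic triketone resists deprotonation at C3'; dilute hydroxide, moderate temperature and exclusion of air limit the remaining risk.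

Step 9
Reactants: 16 5-[(2R,3R)-4-bromo-6-methoxy-2-(4-methoxyphenyl)-2,3-dihydro-1-benzofuran-3-yl]benzene-1,3-diol
Product: 17 (2R,3R)-4-bromo-3-(3,5-dimethoxyphenyl)-6-methoxy-2-(4-methoxyphenyl)-2,3-dihydro-1-benzofuran
Conditions: MeI, K2CO3, acetone, 50 °C
Reagents that add atoms: iodomethane, CI
Why: Williamson O-methylation of the two phenols, which would otherwise quench the organomagnesium reagent of step 11.

Step 10
Reactants: 18 4-methoxybenzaldehyde; 19 1-ethynyl-3,5-dimethoxybenzene
Product: 21 (1R)-3-(3,5-dimethoxyphenyl)-1-(4-methoxyphenyl)prop-2-yn-1-ol, via alkynylzinc 20 (not isolated)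
Conditions: 19, Et2Zn (2 equiv), toluene, reflux; then (S)-BINOL (20 mol%), Ti(OiPr)4 (50 mol%), 18, CH2Cl2, rt
Reagents that add atoms: none
Why: Catalytic asymmetric addition of an alkynylzinc reagent to an aromatic aldehyde; the titanium BINOLate shields one face of the aldehyde and (S)-BINOL is expected to give the R carbinol.

Step 11
Reactants: 17 (2R,3R)-4-bromo-3-(3,5-dimethoxyphenyl)-6-methoxy-2-(4-methoxyphenyl)-2,3-dihydro-1-benzofuran; 21 (1R)-3-(3,5-dimethoxyphenyl)-1-(4-methoxyphenyl)prop-2-yn-1-ol
Product: 26 (5R)-4-DBF-3-(3,5-dimethoxyphenyl)-5-(4-methoxyphenyl)furan-2(5H)-one, via aryl Grignard 22 (not isolated), via magnesium alkoxide 23 (not isolated), via alkenylmagnesium chelate 24 (not isolated), via hydroxy acid 25 (not isolated)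
Conditions: 17, Mg, LiCl, THF, 40 °C; 21, i-PrMgCl (1.0 equiv), THF, 0 °C; combine, CuI (10 mol%), THF–toluene, 25 → 70 °C; CO2, 0 °C; 1 M HCl to pH 3, 0 °C → rt
Reagents that add atoms: carbon dioxide, O=C=O
Why: After exchange between 22 and the alkoxide 23 the aryl group should be delivered to the alkyne carbon next to the carbinol while magnesium ends on the distal, aryl-stabilised carbon, cis to the alkoxide in a five-membered chelate (copper-catalysed anti-carbomagnesiation of a propargylic alcohol). Carboxylation of the alkenyl–magnesium bond with retention and acidification give the Z hydroxy acid 25, which lactonises spontaneously; the carbinol C–O bond is never broken, so the R centre of 21 becomes C5 of 26.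

Step 12
Reactants: 26 (5R)-4-DBF-3-(3,5-dimethoxyphenyl)-5-(4-methoxyphenyl)furan-2(5H)-one
Product: 27 (3R,4S,5S)-4-DBF-3-(3,5-dimethoxyphenyl)-5-(4-methoxyphenyl)oxolan-2-one (3,4-cis, 4,5-cis)
Conditions: H2 (4 atm), 10% Pd/C, EtOAc, rt
Reagents that add atoms: none
Why: Heterogeneous syn hydrogenation of a butenolide: both hydrogens should arrive from the face opposite the C5 aryl group, so the aryl groups on C3, C4 and C5 end up cis; an aprotic solvent and the absence of acid are chosen to disfavour hydrogenolysis of the benzylic lactone C–O bond.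

Step 13
Reactants: 27 (3R,4S,5S)-4-DBF-3-(3,5-dimethoxyphenyl)-5-(4-methoxyphenyl)oxolan-2-one
Product: 28 (3R,4S,5S)-4-DBF-3-(3,5-dimethoxyphenyl)-5-(4-methoxyphenyl)oxolan-2-ol (both anomers)
Conditions: DIBAL-H (1.2 equiv), CH2Cl2, −78 °C; Rochelle salt
Reagents that add atoms: none
Why: DIBAL-H reduction of a lactone should stop at the aluminium hemiacetal at −78 °C and give the lactol on work-up; the reagent is not basic, so the epimerisable C3 centre is left alone.

Step 14
Reactants: 28 (3R,4S,5S)-4-DBF-3-(3,5-dimethoxyphenyl)-5-(4-methoxyphenyl)oxolan-2-ol; 29 potassium (4-methoxyphenyl)trifluoroborate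
Product: 30 (2S,3R,4S,5S)-4-DBF-3-(3,5-dimethoxyphenyl)-2,5-bis(4-methoxyphenyl)oxolane
Conditions: 29 (2.5 equiv), BF3·OEt2 (3 equiv), MeCN–CH2Cl2, −40 → 0 °C
Reagents that add atoms: none
Why: BF3 ionises the lactol to a cyclic oxocarbenium ion and the aryltrifluoroborate transfers its aryl group by ipso attack, so only the 4-methoxyphenyl isomer can form (Lewis-acid-promoted addition of an organotrifluoroborate to an oxocarbenium ion). Attack from the face opposite the three cis aryl groups should place the new aryl trans to C3 (2S); low temperature limits proton loss from C3 and ionisation at C5.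

Step 15
Reactants: 30 (2S,3R,4S,5S)-4-DBF-3-(3,5-dimethoxyphenyl)-2,5-bis(4-methoxyphenyl)oxolane
Product: 31 5-[(2S,3R,4S,5S)-4-[(2R,3R)-3-(3,5-dihydroxyphenyl)-6-hydroxy-2-(4-hydroxyphenyl)-2,3-dihydro-1-benzofuran-4-yl]-2,5-bis(4-hydroxyphenyl)oxolan-3-yl]benzene-1,3-diol (CNP0202577.3)
Conditions: BBr3 (16 equiv), CH2Cl2, −78 → 0 °C; MeOH at −78 °C, then aq. NaHCO3
Reagents that add atoms: none
Why: Lewis-acid cleavage of the eight aryl methyl ethers (BBr3 demethylation); the reagent is added at −78 °C, the mixture is kept at or below 0 °C and quenched cold, so that the benzylic C–O bonds of both heterocycles are exposed to the Lewis acid as briefly as possible.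

## Compound list

1 | 1-bromo-3,5-dimethoxybenzene | COc1cc(Br)cc(OC)c1 | starting material
2 | methyl chlorooxoacetate | COC(=O)C(Cl)=O | starting material
3 | methyl 2-(2-bromo-4,6-dimethoxyphenyl)-2-oxoacetate (not isolated) | COC(=O)C(=O)c1c(Br)cc(OC)cc1OC | intermediate
4 | methyl 2-(2-bromo-6-hydroxy-4-methoxyphenyl)-2-oxoacetate | COC(=O)C(=O)c1c(Br)cc(OC)cc1O | intermediate
5 | 4-methoxybenzyl chloride | COc1ccc(CCl)cc1 | starting material
6 | methyl 2-{2-bromo-4-methoxy-6-[(4-methoxybenzyl)oxy]phenyl}-2-oxoacetate | COC(=O)C(=O)c1c(Br)cc(OC)cc1OCc1ccc(OC)cc1 | intermediate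
7 | N-tosylhydrazone of 6 (not isolated) | COC(=O)C(=NNS(=O)(=O)c1ccc(C)cc1)c1c(Br)cc(OC)cc1OCc1ccc(OC)cc1 | intermediate
8 | methyl 2-{2-bromo-4-methoxy-6-[(4-methoxybenzyl)oxy]phenyl}-2-diazoacetate | COC(=O)C(=[N+]=[N-])c1c(Br)cc(OC)cc1OCc1ccc(OC)cc1 | intermediate
9 | methyl (2R,3S)-4-bromo-6-methoxy-2-(4-methoxyphenyl)-2,3-dihydro-1-benzofuran-3-carboxylate, cis (not isolated) | Brc1cc(OC)cc2c1[C@H](C(=O)OC)[C@H](c1ccc(OC)cc1)O2 | intermediate
10 | methyl (2R,3R)-4-bromo-6-methoxy-2-(4-methoxyphenyl)-2,3-dihydro-1-benzofuran-3-carboxylate, trans | Brc1cc(OC)cc2c1[C@@H](C(=O)OC)[C@H](c1ccc(OC)cc1)O2 | intermediate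
11 | (2R,3R)-4-bromo-6-methoxy-2-(4-methoxyphenyl)-2,3-dihydro-1-benzofuran-3-carbaldehyde, trans | Brc1cc(OC)cc2c1[C@@H](C=O)[C@H](c1ccc(OC)cc1)O2 | intermediate
12 | acetylacetone (pentane-2,4-dione) | CC(=O)CC(C)=O | starting material
13 | dilithio acetylacetone, the 1,3-dianion (not isolated) | C=C(O[Li])C=C(C)O[Li] | intermediate
14 | 6-[(2R,3S)-4-bromo-6-methoxy-2-(4-methoxyphenyl)-2,3-dihydro-1-benzofuran-3-yl]-6-hydroxyhexane-2,4-dione, ring trans, both carbinol epimers | Brc1cc(OC)cc2c1[C@@H](C(O)CC(=O)CC(C)=O)[C@H](c1ccc(OC)cc1)O2 | intermediate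
15 | 1-[(2R,3R)-4-bromo-6-methoxy-2-(4-methoxyphenyl)-2,3-dihydro-1-benzofuran-3-yl]hexane-1,3,5-trione, trans | Brc1cc(OC)cc2c1[C@@H](C(=O)CC(=O)CC(C)=O)[C@H](c1ccc(OC)cc1)O2 | intermediate
16 | 5-[(2R,3R)-4-bromo-6-methoxy-2-(4-methoxyphenyl)-2,3-dihydro-1-benzofuran-3-yl]benzene-1,3-diol, trans | Brc1cc(OC)cc2c1[C@@H](c1cc(O)cc(O)c1)[C@H](c1ccc(OC)cc1)O2 | intermediate
17 | (2R,3R)-4-bromo-3-(3,5-dimethoxyphenyl)-6-methoxy-2-(4-methoxyphenyl)-2,3-dihydro-1-benzofuran | Brc1cc(OC)cc2c1[C@@H](c1cc(OC)cc(OC)c1)[C@H](c1ccc(OC)cc1)O2 | intermediate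
18 | 4-methoxybenzaldehyde | COc1ccc(C=O)cc1 | starting material
19 | 1-ethynyl-3,5-dimethoxybenzene | COc1cc(C#C)cc(OC)c1 | starting material
20 | ethyl[(3,5-dimethoxyphenyl)ethynyl]zinc (not isolated) | CC[Zn]C#Cc1cc(OC)cc(OC)c1 | intermediate
21 | (1R)-3-(3,5-dimethoxyphenyl)-1-(4-methoxyphenyl)prop-2-yn-1-ol | COc1ccc([C@@H](O)C#Cc2cc(OC)cc(OC)c2)cc1 | intermediate
22 | DBF-magnesium bromide (not isolated) | Br[Mg]c1cc(OC)cc2c1[C@@H](c1cc(OC)cc(OC)c1)[C@H](c1ccc(OC)cc1)O2 | intermediate
23 | chloromagnesium (1R)-3-(3,5-dimethoxyphenyl)-1-(4-methoxyphenyl)prop-2-yn-1-olate (not isolated) | COc1ccc([C@@H](O[Mg]Cl)C#Cc2cc(OC)cc(OC)c2)cc1 | intermediate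
24 | (5R)-4-DBF-3-(3,5-dimethoxyphenyl)-5-(4-methoxyphenyl)-2,5-dihydro-1,2-oxamagnesole, cyclic alkenylmagnesium alkoxide (not isolated) | COc1ccc([C@H]2O[Mg]C(c3cc(OC)cc(OC)c3)=C2c2cc(OC)cc3c2[C@@H](c2cc(OC)cc(OC)c2)[C@H](c2ccc(OC)cc2)O3)cc1 | intermediate
25 | (2Z,4R)-3-DBF-2-(3,5-dimethoxyphenyl)-4-hydroxy-4-(4-methoxyphenyl)but-2-enoic acid (not isolated) | COc1ccc([C@@H](O)/C(c2cc(OC)cc3c2[C@@H](c2cc(OC)cc(OC)c2)[C@H](c2ccc(OC)cc2)O3)=C(\C(=O)O)c2cc(OC)cc(OC)c2)cc1 | intermediate
26 | (5R)-4-DBF-3-(3,5-dimethoxyphenyl)-5-(4-methoxyphenyl)furan-2(5H)-one | COc1ccc([C@H]2OC(=O)C(c3cc(OC)cc(OC)c3)=C2c2cc(OC)cc3c2[C@@H](c2cc(OC)cc(OC)c2)[C@H](c2ccc(OC)cc2)O3)cc1 | intermediate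
27 | (3R,4S,5S)-4-DBF-3-(3,5-dimethoxyphenyl)-5-(4-methoxyphenyl)oxolan-2-one, all cis | COc1ccc([C@H]2OC(=O)[C@@H](c3cc(OC)cc(OC)c3)[C@H]2c2cc(OC)cc3c2[C@@H](c2cc(OC)cc(OC)c2)[C@H](c2ccc(OC)cc2)O3)cc1 | intermediate
28 | (3R,4S,5S)-4-DBF-3-(3,5-dimethoxyphenyl)-5-(4-methoxyphenyl)oxolan-2-ol, both anomers | COc1ccc([C@H]2OC(O)[C@@H](c3cc(OC)cc(OC)c3)[C@H]2c2cc(OC)cc3c2[C@@H](c2cc(OC)cc(OC)c2)[C@H](c2ccc(OC)cc2)O3)cc1 | intermediate
29 | potassium (4-methoxyphenyl)trifluoroborate | COc1ccc([B-](F)(F)F)cc1.[K+] | starting material
30 | (2S,3R,4S,5S)-4-DBF-3-(3,5-dimethoxyphenyl)-2,5-bis(4-methoxyphenyl)oxolane | COc1ccc([C@H]2O[C@H](c3ccc(OC)cc3)[C@@H](c3cc(OC)cc(OC)c3)[C@H]2c2cc(OC)cc3c2[C@@H](c2cc(OC)cc(OC)c2)[C@H](c2ccc(OC)cc2)O3)cc1 | intermediate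
31 | 5-[(2S,3R,4S,5S)-4-[(2R,3R)-3-(3,5-dihydroxyphenyl)-6-hydroxy-2-(4-hydroxyphenyl)-2,3-dihydro-1-benzofuran-4-yl]-2,5-bis(4-hydroxyphenyl)oxolan-3-yl]benzene-1,3-diol | Oc1ccc([C@H]2O[C@H](c3ccc(O)cc3)[C@@H](c3cc(O)cc(O)c3)[C@H]2c2cc(O)cc3c2[C@@H](c2cc(O)cc(O)c2)[C@H](c2ccc(O)cc2)O3)cc1 | target

## Step count and least certain steps

Total: 15 steps. Longest linear sequence: 14 steps (steps 1–9, then 11–15); step 10 makes the second fragment.

Step 8 (key step). The most likely failure is a slow aldol at the hindered C1 carbonyl, which would give time for hydroxide-induced cleavage of the triketone chain or for opening of the furan ring with loss of C2'. The fallback builds the same ring by a Michael–Claisen sequence and sets out from 11.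
- Wittig reaction with 1-(triphenylphosphoranylidene)propan-2-one (toluene, 80 °C) should give the enone (3E)-4-[(2R,3R)-4-bromo-6-methoxy-2-(4-methoxyphenyl)-2,3-dihydro-1-benzofuran-3-yl]but-3-en-2-one F1.
- Michael addition of dimethyl malonate and Claisen ring closure (NaOMe, MeOH, reflux) should give methyl 6-[(2R,3R)-4-bromo-6-methoxy-2-(4-methoxyphenyl)-2,3-dihydro-1-benzofuran-3-yl]-2,4-dioxocyclohexane-1-carboxylate F2.
- Saponification and decarboxylation (aq. NaOH, then HCl, 60 °C) would give 5-[(2R,3R)-4-bromo-6-methoxy-2-(4-methoxyphenyl)-2,3-dihydro-1-benzofuran-3-yl]cyclohexane-1,3-dione F3.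
- Oxidative aromatisation with I2 in methanol at reflux is expected to give the aryl methyl ethers, any monomethyl ether being completed under the conditions of step 9, so the sequence comes back to the route at 17.

Step 4. The ortho bromine twists the carbene out of the plane of its aryl ring and makes it more reactive, so enantioselectivity or 1,5-site selectivity of the insertion may erode. The fallback replaces asymmetric catalysis by resolution. From 8, Rh2(OAc)4 (CH2Cl2, rt) followed by NaOMe/MeOH should give the racemic trans ester methyl (2RS,3RS)-4-bromo-6-methoxy-2-(4-methoxyphenyl)-2,3-dihydro-1-benzofuran-3-carboxylate F4. Its enantiomers would be separated by preparative chromatography on a chiral stationary phase, which returns to the route at 10.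

Step 11. The hindered aryl–magnesium bond may add too slowly to the internal alkyne, so that protonation or homocoupling of 22, or ionisation and racemisation of the doubly activated alkoxide at 70 °C, take over. The fallback is a cross-coupling that sets out from 17.
- 22 is made as before and transmetallated with ZnCl2 to DBF-zinc chloride F5.
- The partner is made from racemic methyl 4-methoxymandelate and (3,5-dimethoxyphenyl)acetyl chloride (pyridine), which give methyl 2-{[(3,5-dimethoxyphenyl)acetyl]oxy}-2-(4-methoxyphenyl)acetate F6.
- Dieckmann condensation (LiHMDS, THF, −78 °C) gives the tetronic acid 3-(3,5-dimethoxyphenyl)-4-hydroxy-5-(4-methoxyphenyl)furan-2(5H)-one F7.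
- Tf2O with i-Pr2NEt gives 4-(3,5-dimethoxyphenyl)-2-(4-methoxyphenyl)-5-oxo-2,5-dihydrofuran-3-yl trifluoromethanesulfonate F8.
- Negishi coupling of F5 with F8 (Pd(PPh3)4, a zerovalent palladium catalyst, THF, 50 °C) should give 26 together with its C5 epimer (5S)-4-DBF-3-(3,5-dimethoxyphenyl)-5-(4-methoxyphenyl)furan-2(5H)-one F9.
- Because the DBF half is a single enantiomer, the two are diastereomers and would be separated by chromatography, which returns to the route at 26 at the cost of half the material.

Step 12. The allylic and benzylic C5–O bond may be hydrogenolysed before or after the hindered tetrasubstituted double bond is saturated, or reduction may stall. The fallback replaces surface hydrogenation by conjugate hydride addition and kinetic protonation. From 26, [(Ph3P)CuH]6 (5 mol%) with PhMe2SiH (toluene, rt) should deliver hydride to C4 from the face opposite the C5 aryl group and give the silyl ketene acetal {[4-DBF-3-(3,5-dimethoxyphenyl)-5-(4-methoxyphenyl)-4,5-dihydrofuran-2-yl]oxy}dimethyl(phenyl)silane (4,5-cis) F10. Protonation at −78 °C (acetic acid, then fluoride work-up) from the face opposite the C4 aryl group should give the all-cis lactone and return to the route at 27.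

Step 14. The oxocarbenium ion may lose the C3 proton (which would scramble C3 through a dihydrofuran), BF3 may ionise the C5–O bond, or aryl transfer may be too slow. The fallback avoids the strong Lewis acid. From 28, benzenesulfinic acid and CaCl2 (CH2Cl2, rt) should give the anomeric sulfone (3R,4S,5S)-4-DBF-3-(3,5-dimethoxyphenyl)-5-(4-methoxyphenyl)-2-(phenylsulfonyl)oxolane F11. Displacement of sulfinate with the arylzinc reagent made from (4-methoxyphenyl)magnesium bromide and ZnBr2 (THF, rt), again from the open face, returns to the route at 30.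

Step 15. The Lewis acid may ionise a benzylic C–O bond, most seriously in the oxolane, where ring opening can be followed by Friedel–Crafts capture by a neighbouring ring or by reclosure with epimerisation at C5; cleavage of all eight ethers may also be incomplete. The fallback changes from electrophilic to nucleophilic dealkylation in a basic, non-ionising medium: from 30, sodium ethanethiolate in DMF at 130 °C under argon would remove the methyl groups by SN2 attack at carbon, and acidification would give 31 directly. No new isolated compound is involved.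

## Further compounds

F1 | step 8 | (3E)-4-[(2R,3R)-4-bromo-6-methoxy-2-(4-methoxyphenyl)-2,3-dihydro-1-benzofuran-3-yl]but-3-en-2-one | Brc1cc(OC)cc2c1[C@@H](/C=C/C(C)=O)[C@H](c1ccc(OC)cc1)O2
F2 | step 8 | methyl 6-[(2R,3R)-4-bromo-6-methoxy-2-(4-methoxyphenyl)-2,3-dihydro-1-benzofuran-3-yl]-2,4-dioxocyclohexane-1-carboxylate (mixture of isomers) | Brc1cc(OC)cc2c1[C@@H](C1CC(=O)CC(=O)C1C(=O)OC)[C@H](c1ccc(OC)cc1)O2
F3 | step 8 | 5-[(2R,3R)-4-bromo-6-methoxy-2-(4-methoxyphenyl)-2,3-dihydro-1-benzofuran-3-yl]cyclohexane-1,3-dione | Brc1cc(OC)cc2c1[C@@H](C1CC(=O)CC(=O)C1)[C@H](c1ccc(OC)cc1)O2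
F4 | step 4 | methyl (2RS,3RS)-4-bromo-6-methoxy-2-(4-methoxyphenyl)-2,3-dihydro-1-benzofuran-3-carboxylate, racemic trans | Brc1cc(OC)cc2c1[C@@H](C(=O)OC)[C@H](c1ccc(OC)cc1)O2.Brc1cc(OC)cc2c1[C@H](C(=O)OC)[C@@H](c1ccc(OC)cc1)O2
F5 | step 11 | DBF-zinc chloride | Cl[Zn]c1cc(OC)cc2c1[C@@H](c1cc(OC)cc(OC)c1)[C@H](c1ccc(OC)cc1)O2
F6 | step 11 | methyl 2-{[(3,5-dimethoxyphenyl)acetyl]oxy}-2-(4-methoxyphenyl)acetate, racemic | COC(=O)C(OC(=O)Cc1cc(OC)cc(OC)c1)c1ccc(OC)cc1
F7 | step 11 | 3-(3,5-dimethoxyphenyl)-4-hydroxy-5-(4-methoxyphenyl)furan-2(5H)-one, racemic | COc1ccc(C2OC(=O)C(c3cc(OC)cc(OC)c3)=C2O)cc1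
F8 | step 11 | 4-(3,5-dimethoxyphenyl)-2-(4-methoxyphenyl)-5-oxo-2,5-dihydrofuran-3-yl trifluoromethanesulfonate, racemic | COc1ccc(C2OC(=O)C(c3cc(OC)cc(OC)c3)=C2OS(=O)(=O)C(F)(F)F)cc1
F9 | step 11 | (5S)-4-DBF-3-(3,5-dimethoxyphenyl)-5-(4-methoxyphenyl)furan-2(5H)-one, C5 epimer of 26 | COc1ccc([C@@H]2OC(=O)C(c3cc(OC)cc(OC)c3)=C2c2cc(OC)cc3c2[C@@H](c2cc(OC)cc(OC)c2)[C@H](c2ccc(OC)cc2)O3)cc1
F10 | step 12 | {[4-DBF-3-(3,5-dimethoxyphenyl)-5-(4-methoxyphenyl)-4,5-dihydrofuran-2-yl]oxy}dimethyl(phenyl)silane, 4,5-cis | COc1ccc([C@H]2OC(O[Si](C)(C)c3ccccc3)=C(c3cc(OC)cc(OC)c3)[C@H]2c2cc(OC)cc3c2[C@@H](c2cc(OC)cc(OC)c2)[C@H](c2ccc(OC)cc2)O3)cc1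
F11 | step 14 | (3R,4S,5S)-4-DBF-3-(3,5-dimethoxyphenyl)-5-(4-methoxyphenyl)-2-(phenylsulfonyl)oxolane, both anomers | COc1ccc([C@H]2OC(S(=O)(=O)c3ccccc3)[C@@H](c3cc(OC)cc(OC)c3)[C@H]2c2cc(OC)cc3c2[C@@H](c2cc(OC)cc(OC)c2)[C@H](c2ccc(OC)cc2)O3)cc1
F0 | step 15 | none | none
A1 | alternative 1 | 4,5-dihydrofuran (enol ether) with all four aryl groups, the two sp3 carbons trans | COc1ccc(C2O[C@H](c3ccc(OC)cc3)[C@@H](c3cc(OC)cc(OC)c3)C=2c2cc(OC)cc3c2[C@@H](c2cc(OC)cc(OC)c2)[C@H](c2ccc(OC)cc2)O3)cc1
A2 | alternative 1 | 2-DBF-3-(3,5-dimethoxyphenyl)-1-(4-methoxyphenyl)prop-2-en-1-one, alkene geometry left open | COc1ccc(C(=O)C(=Cc2cc(OC)cc(OC)c2)c2cc(OC)cc3c2[C@@H](c2cc(OC)cc(OC)c2)[C@H](c2ccc(OC)cc2)O3)cc1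
A3 | alternative 1 | 1-(diazomethyl)-4-methoxybenzene | COc1ccc(C=[N+]=[N-])cc1
A4 | alternative 2 | 2-hydroxy-4-methoxy-6-(oxolan-3-yl)phenyl 3,5-dimethoxyphenyl ketone, oxolane configured as in 30 | COc1ccc([C@H]2O[C@H](c3ccc(OC)cc3)[C@@H](c3cc(OC)cc(OC)c3)[C@H]2c2cc(OC)cc(O)c2C(=O)c2cc(OC)cc(OC)c2)cc1
A5 | alternative 2 | 1-(3,5-dimethoxyphenyl)-3-[4-(3,5-dimethoxyphenyl)-2,5-bis(4-methoxyphenyl)oxolan-3-yl]prop-2-yn-1-one, oxolane configured as in 30 | COc1ccc([C@H]2O[C@H](c3ccc(OC)cc3)[C@@H](c3cc(OC)cc(OC)c3)[C@H]2C#CC(=O)c2cc(OC)cc(OC)c2)cc1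
A6 | alternative 2 | 1,3-dimethoxy-1-(trimethylsilyloxy)buta-1,3-diene | COC(=C)C=C(OC)O[Si](C)(C)C
A7 | alternative 3 | (2R,3R)-4-bromo-3-(3,5-dimethoxyphenyl)-6-methoxy-2-(4-methoxyphenyl)-2,3-dihydro-1-benzofuran, identical with 17 | Brc1cc(OC)cc2c1[C@@H](c1cc(OC)cc(OC)c1)[C@H](c1ccc(OC)cc1)O2
A8 | alternative 3 | 3-bromo-2-[1-(3,5-dimethoxyphenyl)-2-(4-methoxyphenyl)ethenyl]-5-methoxyphenol | COc1ccc(C=C(c2cc(OC)cc(OC)c2)c2c(O)cc(OC)cc2Br)cc1
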